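**Retrosynthetic overview**
1. Ring numbering used for all atom labels: C1(CO2Me)=C2–C3(OAc)–C4H2–C5(Me)=C6–C7=C8(iPr)–C9H2–C10(OH)–C11(CO2Me)=C12–C13H2–C14H2, one fourteen-membered carbocycle; macrocycles are named with it. The strategy rests on C3, a homoallylic carbinol whose C4 methylene runs into the E-C5=C6 bond of the C5–C8 diene: the product pattern of a carbonyl-ene reaction between a C3 aldehyde and a 2-methylallyl group (C4=C5(Me)–C6H2).
2. Key disconnection C3–C4 (C5=C6 and O–H arise in the same event): a type 2 macrocyclic carbonyl-ene reaction of ynal 25 closes the only ring. The C1 enoate is then grown from the C3–C2≡C1 propargylic alcohol by trans-hydroalumination, iodination and methoxycarbonylation.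
3. The C11 ester is carried through the Lewis-acid and hydride steps as CH2OTBS; its carbon comes from hydroxyl-directed trans-hydrostannation and carbonylation of C11≡C12.
4. C6–C5 by palladium-catalysed allyl–alkenyl coupling; C7=C8 (C6 and C9 cis) by a lactonising Horner–Wadsworth–Emmons reaction; C10 by a boron aldol of 3-methylbutan-2-one with an ynal from hexa-1,5-diyne.

Key step: step 16

Remark: (−)-Ipc2BCl (step 3) and the (R)-BINOL–titanium Lewis acid (step 16) are each assumed to direct attack to the Re face of the aldehyde, by analogy with unsubstituted enol borinates and with glyoxylate–ene reactions; the antipodal reagent would be taken if the sense proved opposite.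

**Route**

Step 1
Reactants: 1 hexa-1,5-diyne
Product: 3 trimethyl(hexa-1,5-diyn-1-yl)silane, via lithium hexa-1,5-diyn-1-ide 2 (not isolated)
Conditions: 1 (3 equiv), n-BuLi (1 equiv), THF, −78 °C; Me3SiCl, −78 °C → rt; unreacted 1 distilled off
Reagents that add atoms: chlorotrimethylsilane, C[Si](C)(C)Cl
Why: Deprotonation of one terminal alkyne and C-silylation of the acetylide, with excess diyne to hold bis-silylation down; the silyl cap keeps C1≡C2 out of the later acetylide and ruthenium chemistry.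

Step 2
Reactants: 3 trimethyl(hexa-1,5-diyn-1-yl)silane
Product: 5 7-(trimethylsilyl)hepta-2,6-diynal, via lithium 6-(trimethylsilyl)hexa-1,5-diyn-1-ide 4 (not isolated)
Conditions: n-BuLi, THF, −78 °C; DMF, −78 → 0 °C; reverse quench into cold pH 6 phosphate buffer
Reagents that add atoms: N,N-dimethylformamide, CN(C)C=O
Why: Formylation of a lithium acetylide with DMF should give the ynal (future C10) after buffered hydrolysis of the hemiaminal salt.

Step 3
Reactants: 5 7-(trimethylsilyl)hepta-2,6-diynal; 6 3-methylbutan-2-one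
Product: 8 (5R)-5-hydroxy-2-methyl-11-(trimethylsilyl)undeca-6,10-diyn-3-one, via diisopinocampheylboron enolate of 3-methylbutan-2-one 7 (not isolated)
Conditions: 6, (−)-Ipc2BCl, Et3N, Et2O, 0 °C; then 5, −78 → −20 °C; H2O2, MeOH, pH 7 buffer, 0 °C
Reagents that add atoms: none
Why: Reagent-controlled boron aldol reaction: the ketone is enolised on its methyl side and the isopinocampheyl ligands should steer the enolate to the Re face of the ynal in a cyclic transition state, setting C10 as R.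

Step 4
Reactants: 8 (5R)-5-hydroxy-2-methyl-11-(trimethylsilyl)undeca-6,10-diyn-3-one; 9 diethylphosphonoacetic acid
Product: 10 (5R)-2-methyl-3-oxo-11-(trimethylsilyl)undeca-6,10-diyn-5-yl (diethoxyphosphoryl)acetate
Conditions: DCC, DMAP (5 mol%), CH2Cl2, 0 °C
Reagents that add atoms: none
Why: Steglich esterification of the propargylic alcohol, run cold and with little DMAP so that β-elimination of the β-acyloxy ketone should stay slow.

Step 5
Reactants: 10 (5R)-2-methyl-3-oxo-11-(trimethylsilyl)undeca-6,10-diyn-5-yl (diethoxyphosphoryl)acetate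
Product: 11 (6R)-4-isopropyl-6-[6-(trimethylsilyl)hexa-1,5-diyn-1-yl]-5,6-dihydro-2H-pyran-2-one
Conditions: LiCl, iPr2NEt, MeCN, rt
Reagents that add atoms: none
Why: Intramolecular Horner–Wadsworth–Emmons reaction under mild base; the six-membered lactone forces the ester carbon (C6) and C9 to be cis on the new C7=C8 bond, and C10 is untouched.

Step 6
Reactants: 11 (6R)-4-isopropyl-6-[6-(trimethylsilyl)hexa-1,5-diyn-1-yl]-5,6-dihydro-2H-pyran-2-one
Product: 12 (2E,5R)-3-isopropyl-11-(trimethylsilyl)undec-2-ene-6,10-diyne-1,5-diol (CH2OH and C4 cis on the double bond)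
Conditions: iBu2AlH (4 equiv), CH2Cl2, −78 → 0 °C; aqueous tartrate work-up
Reagents that add atoms: none
Why: Exhaustive 1,2-reduction of the unsaturated lactone by an aluminium hydride should give the diol with the ring-derived alkene geometry kept; the triple bonds are not hydroaluminated at this temperature.

Step 7
Reactants: 12 (2E,5R)-3-isopropyl-11-(trimethylsilyl)undec-2-ene-6,10-diyne-1,5-diol
Product: 13 (2E,5R,6Z)-3-isopropyl-6-(tributylstannyl)-11-(trimethylsilyl)undeca-2,6-dien-10-yne-1,5-diol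
Conditions: [Cp*RuCl]4 (2.5 mol%), Bu3SnH (1.1 equiv, slow addition), CH2Cl2, rt
Reagents that add atoms: tributyltin hydride, CCCC[SnH](CCCC)CCCC
Why: Hydroxyl-directed ruthenium-catalysed trans-hydrostannation: hydrogen bonding of the free C10 hydroxyl to the chloride on ruthenium should favour C11≡C12 over the silyl-capped triple bond and place tin on proximal C11, and the anti addition of H and Sn fixes C10 and C13 trans.

Step 8
Reactants: 13 (2E,5R,6Z)-3-isopropyl-6-(tributylstannyl)-11-(trimethylsilyl)undeca-2,6-dien-10-yne-1,5-diol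
Product: 14 methyl (2Z)-2-[(1R,3E)-1,5-dihydroxy-3-isopropylpent-3-en-1-yl]-7-(trimethylsilyl)hept-2-en-6-ynoate
Conditions: Pd(OAc)2 (5 mol%), Ph3As (10 mol%), 1,4-benzoquinone (1.5 equiv), CF3CO2H (20 mol%), CO (1 atm), MeOH, rt
Reagents that add atoms: carbon monoxide, [C-]#[O+]; methanol, CO
Why: Oxidative palladium-catalysed methoxycarbonylation of the alkenylstannane (hydroxyl-assisted tin-to-palladium transfer, CO insertion, methanolysis, reoxidation of palladium by the quinone) with retention of the alkene geometry.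

Step 9
Reactants: 14 methyl (2Z)-2-[(1R,3E)-1,5-dihydroxy-3-isopropylpent-3-en-1-yl]-7-(trimethylsilyl)hept-2-en-6-ynoate
Product: 15 methyl (2Z)-2-[(1R,3E)-5-chloro-1-hydroxy-3-isopropylpent-3-en-1-yl]-7-(trimethylsilyl)hept-2-en-6-ynoate
Conditions: NCS, Me2S, CH2Cl2, −30 → 0 °C; used at once
Reagents that add atoms: N-chlorosuccinimide, O=C1CCC(=O)N1Cl
Why: Corey–Kim chlorination: the unhindered primary allylic alcohol is activated as its alkoxysulfonium salt and displaced by chloride at C6 without allylic shift or loss of geometry, while the hindered C10 alcohol beside the ester should not react.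

Step 10
Reactants: 15 methyl (2Z)-2-[(1R,3E)-5-chloro-1-hydroxy-3-isopropylpent-3-en-1-yl]-7-(trimethylsilyl)hept-2-en-6-ynoate
Product: 16 methyl (2Z)-2-[(1R,3E)-5-chloro-3-isopropyl-1-(triisopropylsilyloxy)pent-3-en-1-yl]-7-(trimethylsilyl)hept-2-en-6-ynoate
Conditions: iPr3SiOTf, 2,6-lutidine, CH2Cl2, −78 → 0 °C
Reagents that add atoms: triisopropylsilyl trifluoromethanesulfonate, CC(C)[Si](C(C)C)(C(C)C)OS(=O)(=O)C(F)(F)F
Why: Silylation of the secondary alcohol with a silyl triflate and a hindered base removes the hydroxyl that could cyclise onto C6 and installs the C10 ether that lasts to the final step.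

Step 11
Reactants: 16 methyl (2Z)-2-[(1R,3E)-5-chloro-3-isopropyl-1-(triisopropylsilyloxy)pent-3-en-1-yl]-7-(trimethylsilyl)hept-2-en-6-ynoate; 17 2-bromopropene
Product: 20 methyl (2Z)-2-[(1R,3E)-3-isopropyl-6-methyl-1-(triisopropylsilyloxy)hepta-3,6-dien-1-yl]-7-(trimethylsilyl)hept-2-en-6-ynoate, via isopropenylmagnesium bromide 18 (not isolated), via isopropenylzinc chloride 19 (not isolated)
Conditions: 17, Mg, THF; ZnCl2, 0 °C; then 16, Pd(PPh3)4 (5 mol%), THF, 0 °C → rt
Reagents that add atoms: none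
Why: Negishi alkenyl–allyl coupling through a π-allylpalladium chloride: the alkenyl group goes to the unsubstituted terminus C6, and because the geometry could only scramble via palladium σ-bonded to fully substituted C8, the cis relation of C6 and C9 should be kept; ester, silyl ether and silylalkyne tolerate the organozinc.

Step 12
Reactants: 20 methyl (2Z)-2-[(1R,3E)-3-isopropyl-6-methyl-1-(triisopropylsilyloxy)hepta-3,6-dien-1-yl]-7-(trimethylsilyl)hept-2-en-6-ynoate
Product: 21 (2E)-2-[(1R,3E)-3-isopropyl-6-methyl-1-(triisopropylsilyloxy)hepta-3,6-dien-1-yl]-7-(trimethylsilyl)hept-2-en-6-yn-1-ol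
Conditions: iBu2AlH (2.5 equiv), CH2Cl2, −78 °C; aqueous tartrate work-up
Reagents that add atoms: none
Why: 1,2-Reduction of the enoate to the allylic alcohol takes the C11 carboxyl carbon to an oxidation level that survives the later hydride step.

Step 13
Reactants: 21 (2E)-2-[(1R,3E)-3-isopropyl-6-methyl-1-(triisopropylsilyloxy)hepta-3,6-dien-1-yl]-7-(trimethylsilyl)hept-2-en-6-yn-1-ol
Product: 22 [(5E,7R,9E)-6-[(tert-butyldimethylsilyloxy)methyl]-9-isopropyl-12-methyl-7-(triisopropylsilyloxy)trideca-5,9,12-trien-1-yn-1-yl]trimethylsilane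
Conditions: t-BuMe2SiCl, imidazole, CH2Cl2, 0 °C → rt
Reagents that add atoms: tert-butyldimethylsilyl chloride, CC(C)(C)[Si](C)(C)Cl
Why: Standard silylation of the primary allylic alcohol gives a silyl ether that can later be removed in the presence of the secondary triisopropylsilyl ether.

Step 14
Reactants: 22 [(5E,7R,9E)-6-[(tert-butyldimethylsilyloxy)methyl]-9-isopropyl-12-methyl-7-(triisopropylsilyloxy)trideca-5,9,12-trien-1-yn-1-yl]trimethylsilane
Product: 23 (5E,7R,9E)-6-[(tert-butyldimethylsilyloxy)methyl]-9-isopropyl-12-methyl-7-(triisopropylsilyloxy)trideca-5,9,12-trien-1-yne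
Conditions: K2CO3 (0.3 equiv), MeOH, rt
Reagents that add atoms: none
Why: Carbonate-catalysed methanolysis of the alkynyl C–Si bond; the O-silyl ethers are stable under these conditions.

Step 15
Reactants: 23 (5E,7R,9E)-6-[(tert-butyldimethylsilyloxy)methyl]-9-isopropyl-12-methyl-7-(triisopropylsilyloxy)trideca-5,9,12-trien-1-yne
Product: 25 (6E,8R,10E)-7-[(tert-butyldimethylsilyloxy)methyl]-10-isopropyl-13-methyl-8-(triisopropylsilyloxy)tetradeca-6,10,13-trien-2-ynal, via C2-lithium acetylide 24 (not isolated)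
Conditions: n-BuLi, THF, −78 °C; DMF, −78 → 0 °C; reverse quench into cold pH 6 phosphate buffer
Reagents that add atoms: N,N-dimethylformamide, CN(C)C=O
Why: Formylation of the lithium acetylide gives the non-enolisable ynal (C3); the doubly allylic C6 hydrogens should not be removed by n-BuLi at −78 °C.

Step 16
Reactants: 25 (6E,8R,10E)-7-[(tert-butyldimethylsilyloxy)methyl]-10-isopropyl-13-methyl-8-(triisopropylsilyloxy)tetradeca-6,10,13-trien-2-ynal
Product: 26 (3R,5E,7E,10R,11E)-11-[(tert-butyldimethylsilyloxy)methyl]-8-isopropyl-5-methyl-10-(triisopropylsilyloxy)cyclotetradeca-5,7,11-trien-1-yn-3-ol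
Conditions: (R)-BINOL (22 mol%), TiCl2(OiPr)2 (20 mol%), 4 Å molecular sieves, CH2Cl2; 25 added by syringe pump to 1 mM, −30 → 0 °C
Reagents that add atoms: none
Why: Proposed new method: the titanium Lewis acid binds the ynal oxygen, the terminal alkene carbon C4 adds to C3 while positive charge builds on tertiary C5, and the doubly allylic C6 hydrogen passes to oxygen through a six-membered transition state, so C3–C4 and C5=C6 form in one event. The closest known reactions are Lewis-acid type 2 intramolecular carbonyl-ene cyclisations to common rings, BINOL–titanium carbonyl-ene reactions of 1,1-disubstituted alkenes with glyoxylates and ester-substituted ynals, and Lewis-acid macrocyclisations of allylstannanes onto ynals; a fourteen-membered ene closure is without precedent. The ring closes 14-exo at the aldehyde carbon with both ene carbons C4 and C5 inside the ring and the tether leaving from C6 (type 2 mode), which a large ring allows because the C6–H bond can reach the carbonyl oxygen. The new C3 centre is set by the (R)-BINOL ligand, which should send C4 to the Re face of the aldehyde (3R), the distant C10 centre not being expected to interfere. The step needs the 2-methylallyl alkene to react before the two trisubstituted alkenes (it is the least hindered, the only one leading to a fourteen-membered ring, and C11=C12 is deactivated by two allylic oxygens), hydrogen loss from C6 and not from the methyl group (double allylic activation, conjugated diene formed) and E geometry at C5=C6 (C4 and C7 anti in the transition state). High dilution should suppress intermolecular reaction, and the ynal cannot enolise.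

Step 17
Reactants: 26 (3R,5E,7E,10R,11E)-11-[(tert-butyldimethylsilyloxy)methyl]-8-isopropyl-5-methyl-10-(triisopropylsilyloxy)cyclotetradeca-5,7,11-trien-1-yn-3-ol
Product: 28 (1Z,3R,5E,7E,10R,11E)-11-[(tert-butyldimethylsilyloxy)methyl]-1-iodo-8-isopropyl-5-methyl-10-(triisopropylsilyloxy)cyclotetradeca-1,5,7,11-tetraen-3-ol, via cyclic sodium alkenylalanate 27 (not isolated)
Conditions: NaAlH2(OCH2CH2OMe)2 (1.5 equiv), THF, 0 °C → rt; then I2, THF, −78 → 0 °C
Reagents that add atoms: iodine, II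
Why: Hydroxyl-directed trans-hydroalumination of the propargylic alcohol: after loss of H2 the alkoxyaluminium hydride delivers hydride to proximal C2 and aluminium to distal C1 in a five-membered alanate, and iodine replaces aluminium with retention, so iodine on C1 is cis to C3.

Step 18
Reactants: 28 (1Z,3R,5E,7E,10R,11E)-11-[(tert-butyldimethylsilyloxy)methyl]-1-iodo-8-isopropyl-5-methyl-10-(triisopropylsilyloxy)cyclotetradeca-1,5,7,11-tetraen-3-ol
Product: 29 (1Z,3R,5E,7E,10R,11E)-11-[(tert-butyldimethylsilyloxy)methyl]-1-iodo-8-isopropyl-5-methyl-10-(triisopropylsilyloxy)cyclotetradeca-1,5,7,11-tetraen-3-yl acetate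
Conditions: Ac2O, pyridine, DMAP (cat.), CH2Cl2, 0 °C
Reagents that add atoms: acetic anhydride, CC(=O)OC(C)=O
Why: Acylation of the secondary allylic alcohol installs the C3 acetate of the target before the ester is made, so that O3 cannot lactonise onto C1 in the next step.

Step 19
Reactants: 29 (1Z,3R,5E,7E,10R,11E)-11-[(tert-butyldimethylsilyloxy)methyl]-1-iodo-8-isopropyl-5-methyl-10-(triisopropylsilyloxy)cyclotetradeca-1,5,7,11-tetraen-3-yl acetate
Product: 30 methyl (1Z,3R,5E,7E,10R,11E)-3-acetoxy-11-[(tert-butyldimethylsilyloxy)methyl]-8-isopropyl-5-methyl-10-(triisopropylsilyloxy)cyclotetradeca-1,5,7,11-tetraene-1-carboxylate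
Conditions: Pd(PPh3)4 (10 mol%), Et3N, CO (1 atm), MeOH–DMF, 45 °C
Reagents that add atoms: carbon monoxide, [C-]#[O+]; methanol, CO
Why: Palladium-catalysed methoxycarbonylation (oxidative addition of the alkenyl iodide to zerovalent palladium, CO insertion, methanolysis) with retention gives the Z-enoate; the C–I bond should react well before the allylic acetate can ionise.

Step 20
Reactants: 30 methyl (1Z,3R,5E,7E,10R,11E)-3-acetoxy-11-[(tert-butyldimethylsilyloxy)methyl]-8-isopropyl-5-methyl-10-(triisopropylsilyloxy)cyclotetradeca-1,5,7,11-tetraene-1-carboxylate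
Product: 31 methyl (1Z,3R,5E,7E,10R,11E)-3-acetoxy-11-(hydroxymethyl)-8-isopropyl-5-methyl-10-(triisopropylsilyloxy)cyclotetradeca-1,5,7,11-tetraene-1-carboxylate
Conditions: HF·pyridine, pyridine, THF, 0 °C
Reagents that add atoms: none
Why: Buffered fluoride desilylation cleaves the primary silyl ether far faster than the hindered secondary triisopropylsilyl ether and leaves acetate and ester intact.

Step 21
Reactants: 31 methyl (1Z,3R,5E,7E,10R,11E)-3-acetoxy-11-(hydroxymethyl)-8-isopropyl-5-methyl-10-(triisopropylsilyloxy)cyclotetradeca-1,5,7,11-tetraene-1-carboxylate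
Product: 32 methyl (1Z,3R,5E,7E,10R,11Z)-3-acetoxy-11-formyl-8-isopropyl-5-methyl-10-(triisopropylsilyloxy)cyclotetradeca-1,5,7,11-tetraene-1-carboxylate
Conditions: Dess–Martin periodinane, CH2Cl2, 0 °C → rt; crude product used at once
Reagents that add atoms: none
Why: Dess–Martin oxidation of the primary allylic alcohol under near-neutral conditions; the enal is not stored, to avoid isomerisation of C11=C12.

Step 22
Reactants: 32 methyl (1Z,3R,5E,7E,10R,11Z)-3-acetoxy-11-formyl-8-isopropyl-5-methyl-10-(triisopropylsilyloxy)cyclotetradeca-1,5,7,11-tetraene-1-carboxylate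
Product: 33 (1Z,3R,5E,7E,10R,11Z)-3-acetoxy-8-isopropyl-1-(methoxycarbonyl)-5-methyl-10-(triisopropylsilyloxy)cyclotetradeca-1,5,7,11-tetraene-11-carboxylic acid
Conditions: NaClO2, NaH2PO4, 2-methylbut-2-ene (excess), t-BuOH–H2O, 0 °C → rt
Reagents that add atoms: sodium chlorite, [Na+].[O-]Cl=O
Why: Pinnick oxidation of the enal to the acid; the alkene scavenger takes up hypochlorous acid and so protects the diene.

Step 23
Reactants: 33 (1Z,3R,5E,7E,10R,11Z)-3-acetoxy-8-isopropyl-1-(methoxycarbonyl)-5-methyl-10-(triisopropylsilyloxy)cyclotetradeca-1,5,7,11-tetraene-11-carboxylic acid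
Product: 34 dimethyl (1Z,3R,5E,7E,10R,11Z)-3-acetoxy-8-isopropyl-5-methyl-10-(triisopropylsilyloxy)cyclotetradeca-1,5,7,11-tetraene-1,11-dicarboxylate
Conditions: Me3SiCHN2, MeOH–toluene, 0 °C
Reagents that add atoms: (trimethylsilyl)diazomethane, C[Si](C)(C)C=[N+]=[N-]
Why: O-Methylation of the carboxylic acid by diazomethane generated from the silyl reagent and methanol; no base is present that could touch the acetate.

Step 24
Reactants: 34 dimethyl (1Z,3R,5E,7E,10R,11Z)-3-acetoxy-8-isopropyl-5-methyl-10-(triisopropylsilyloxy)cyclotetradeca-1,5,7,11-tetraene-1,11-dicarboxylate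
Product: 35 dimethyl (1Z,3R,5E,7E,10R,11Z)-3-acetoxy-10-hydroxy-8-isopropyl-5-methylcyclotetradeca-1,5,7,11-tetraene-1,11-dicarboxylate (CNP0189703.2)
Conditions: HF·pyridine (excess), THF, 0 °C → rt
Reagents that add atoms: none
Why: Fluoride desilylation of the secondary silyl ether under weakly acidic conditions frees the C10 hydroxyl without acyl migration or ester cleavage and should give the target.

**Compound list**
1 | hexa-1,5-diyne | C#CCCC#C | starting material
2 | lithium hexa-1,5-diyn-1-ide | [Li]C#CCCC#C | intermediate (not isolated)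
3 | trimethyl(hexa-1,5-diyn-1-yl)silane | C[Si](C)(C)C#CCCC#C | intermediate
4 | lithium 6-(trimethylsilyl)hexa-1,5-diyn-1-ide | [Li]C#CCCC#C[Si](C)(C)C | intermediate (not isolated)
5 | 7-(trimethylsilyl)hepta-2,6-diynal | O=CC#CCCC#C[Si](C)(C)C | intermediate
6 | 3-methylbutan-2-one | CC(C)C(C)=O | starting material
7 | (3-methylbut-1-en-2-yloxy)diisopinocampheylborane, from (−)-Ipc2BCl | C=C(C(C)C)OB([C@@H]1C[C@@H]2C[C@H]([C@H]1C)C2(C)C)[C@@H]1C[C@@H]2C[C@H]([C@H]1C)C2(C)C | intermediate (not isolated)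
8 | (5R)-5-hydroxy-2-methyl-11-(trimethylsilyl)undeca-6,10-diyn-3-one | C[Si](C)(C)C#CCCC#C[C@H](O)CC(=O)C(C)C | intermediate
9 | diethylphosphonoacetic acid | OC(=O)CP(=O)(OCC)OCC | starting material
10 | (5R)-2-methyl-3-oxo-11-(trimethylsilyl)undeca-6,10-diyn-5-yl (diethoxyphosphoryl)acetate | C[Si](C)(C)C#CCCC#C[C@H](OC(=O)CP(=O)(OCC)OCC)CC(=O)C(C)C | intermediate
11 | (6R)-4-isopropyl-6-[6-(trimethylsilyl)hexa-1,5-diyn-1-yl]-5,6-dihydro-2H-pyran-2-one | O=C1C=C(C(C)C)C[C@H](C#CCCC#C[Si](C)(C)C)O1 | intermediate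
12 | (2E,5R)-3-isopropyl-11-(trimethylsilyl)undec-2-ene-6,10-diyne-1,5-diol | C[Si](C)(C)C#CCCC#C[C@H](O)C/C(C(C)C)=C\CO | intermediate
13 | (2E,5R,6Z)-3-isopropyl-6-(tributylstannyl)-11-(trimethylsilyl)undeca-2,6-dien-10-yne-1,5-diol | C[Si](C)(C)C#CCC/C=C([Sn](CCCC)(CCCC)CCCC)/[C@H](O)C/C(C(C)C)=C\CO | intermediate
14 | methyl (2Z)-2-[(1R,3E)-1,5-dihydroxy-3-isopropylpent-3-en-1-yl]-7-(trimethylsilyl)hept-2-en-6-ynoate | C[Si](C)(C)C#CCC/C=C(C(=O)OC)/[C@H](O)C/C(C(C)C)=C\CO | intermediate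
15 | methyl (2Z)-2-[(1R,3E)-5-chloro-1-hydroxy-3-isopropylpent-3-en-1-yl]-7-(trimethylsilyl)hept-2-en-6-ynoate | C[Si](C)(C)C#CCC/C=C(C(=O)OC)/[C@H](O)C/C(C(C)C)=C\CCl | intermediate
16 | methyl (2Z)-2-[(1R,3E)-5-chloro-3-isopropyl-1-(triisopropylsilyloxy)pent-3-en-1-yl]-7-(trimethylsilyl)hept-2-en-6-ynoate | C[Si](C)(C)C#CCC/C=C(C(=O)OC)/[C@H](O[Si](C(C)C)(C(C)C)C(C)C)C/C(C(C)C)=C\CCl | intermediate
17 | 2-bromopropene | CC(Br)=C | starting material
18 | isopropenylmagnesium bromide | CC(=C)[Mg]Br | intermediate (not isolated)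
19 | isopropenylzinc chloride | CC(=C)[Zn]Cl | intermediate (not isolated)
20 | methyl (2Z)-2-[(1R,3E)-3-isopropyl-6-methyl-1-(triisopropylsilyloxy)hepta-3,6-dien-1-yl]-7-(trimethylsilyl)hept-2-en-6-ynoate | C[Si](C)(C)C#CCC/C=C(C(=O)OC)/[C@H](O[Si](C(C)C)(C(C)C)C(C)C)C/C(C(C)C)=C\CC(C)=C | intermediate
21 | (2E)-2-[(1R,3E)-3-isopropyl-6-methyl-1-(triisopropylsilyloxy)hepta-3,6-dien-1-yl]-7-(trimethylsilyl)hept-2-en-6-yn-1-ol | C[Si](C)(C)C#CCC/C=C(CO)/[C@H](O[Si](C(C)C)(C(C)C)C(C)C)C/C(C(C)C)=C\CC(C)=C | intermediate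
22 | [(5E,7R,9E)-6-[(tert-butyldimethylsilyloxy)methyl]-9-isopropyl-12-methyl-7-(triisopropylsilyloxy)trideca-5,9,12-trien-1-yn-1-yl]trimethylsilane | C[Si](C)(C)C#CCC/C=C(CO[Si](C)(C)C(C)(C)C)/[C@H](O[Si](C(C)C)(C(C)C)C(C)C)C/C(C(C)C)=C\CC(C)=C | intermediate
23 | (5E,7R,9E)-6-[(tert-butyldimethylsilyloxy)methyl]-9-isopropyl-12-methyl-7-(triisopropylsilyloxy)trideca-5,9,12-trien-1-yne | C#CCC/C=C(CO[Si](C)(C)C(C)(C)C)/[C@H](O[Si](C(C)C)(C(C)C)C(C)C)C/C(C(C)C)=C\CC(C)=C | intermediate
24 | lithium acetylide of 23 (Li on C2) | [Li]C#CCC/C=C(CO[Si](C)(C)C(C)(C)C)/[C@H](O[Si](C(C)C)(C(C)C)C(C)C)C/C(C(C)C)=C\CC(C)=C | intermediate (not isolated)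
25 | (6E,8R,10E)-7-[(tert-butyldimethylsilyloxy)methyl]-10-isopropyl-13-methyl-8-(triisopropylsilyloxy)tetradeca-6,10,13-trien-2-ynal | O=CC#CCC/C=C(CO[Si](C)(C)C(C)(C)C)/[C@H](O[Si](C(C)C)(C(C)C)C(C)C)C/C(C(C)C)=C\CC(C)=C | intermediate (key-step precursor)
26 | (3R,5E,7E,10R,11E)-11-[(tert-butyldimethylsilyloxy)methyl]-8-isopropyl-5-methyl-10-(triisopropylsilyloxy)cyclotetradeca-5,7,11-trien-1-yn-3-ol | O[C@H]1C#CCC/C=C(CO[Si](C)(C)C(C)(C)C)/[C@H](O[Si](C(C)C)(C(C)C)C(C)C)C/C(C(C)C)=C\C=C(C)\C1 | intermediate (key-step product)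
27 | sodium bis(2-methoxyethoxy)alanate of 26 with Al bound to O3 and C1 (five-membered ring), H on C2 | [Na+].COCCO[Al-]1(OCCOC)O[C@H]2/C=C1/CC/C=C(CO[Si](C)(C)C(C)(C)C)/[C@H](O[Si](C(C)C)(C(C)C)C(C)C)C/C(C(C)C)=C\C=C(C)\C2 | intermediate (not isolated)
28 | (1Z,3R,5E,7E,10R,11E)-11-[(tert-butyldimethylsilyloxy)methyl]-1-iodo-8-isopropyl-5-methyl-10-(triisopropylsilyloxy)cyclotetradeca-1,5,7,11-tetraen-3-ol | O[C@H]1/C=C(I)/CC/C=C(CO[Si](C)(C)C(C)(C)C)/[C@H](O[Si](C(C)C)(C(C)C)C(C)C)C/C(C(C)C)=C\C=C(C)\C1 | intermediate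
29 | 3-O-acetate of 28 | CC(=O)O[C@H]1/C=C(I)/CC/C=C(CO[Si](C)(C)C(C)(C)C)/[C@H](O[Si](C(C)C)(C(C)C)C(C)C)C/C(C(C)C)=C\C=C(C)\C1 | intermediate
30 | methyl (1Z,3R,5E,7E,10R,11E)-3-acetoxy-11-[(tert-butyldimethylsilyloxy)methyl]-8-isopropyl-5-methyl-10-(triisopropylsilyloxy)cyclotetradeca-1,5,7,11-tetraene-1-carboxylate | CC(=O)O[C@H]1/C=C(C(=O)OC)/CC/C=C(CO[Si](C)(C)C(C)(C)C)/[C@H](O[Si](C(C)C)(C(C)C)C(C)C)C/C(C(C)C)=C\C=C(C)\C1 | intermediate
31 | methyl (1Z,3R,5E,7E,10R,11E)-3-acetoxy-11-(hydroxymethyl)-8-isopropyl-5-methyl-10-(triisopropylsilyloxy)cyclotetradeca-1,5,7,11-tetraene-1-carboxylate | CC(=O)O[C@H]1/C=C(C(=O)OC)/CC/C=C(CO)/[C@H](O[Si](C(C)C)(C(C)C)C(C)C)C/C(C(C)C)=C\C=C(C)\C1 | intermediate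
32 | methyl (1Z,3R,5E,7E,10R,11Z)-3-acetoxy-11-formyl-8-isopropyl-5-methyl-10-(triisopropylsilyloxy)cyclotetradeca-1,5,7,11-tetraene-1-carboxylate | CC(=O)O[C@H]1/C=C(C(=O)OC)/CC/C=C(C=O)/[C@H](O[Si](C(C)C)(C(C)C)C(C)C)C/C(C(C)C)=C\C=C(C)\C1 | intermediate
33 | (1Z,3R,5E,7E,10R,11Z)-3-acetoxy-8-isopropyl-1-(methoxycarbonyl)-5-methyl-10-(triisopropylsilyloxy)cyclotetradeca-1,5,7,11-tetraene-11-carboxylic acid | CC(=O)O[C@H]1/C=C(C(=O)OC)/CC/C=C(C(=O)O)/[C@H](O[Si](C(C)C)(C(C)C)C(C)C)C/C(C(C)C)=C\C=C(C)\C1 | intermediate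
34 | dimethyl (1Z,3R,5E,7E,10R,11Z)-3-acetoxy-8-isopropyl-5-methyl-10-(triisopropylsilyloxy)cyclotetradeca-1,5,7,11-tetraene-1,11-dicarboxylate | CC(=O)O[C@H]1/C=C(C(=O)OC)/CC/C=C(C(=O)OC)/[C@H](O[Si](C(C)C)(C(C)C)C(C)C)C/C(C(C)C)=C\C=C(C)\C1 | intermediate
35 | dimethyl (1Z,3R,5E,7E,10R,11Z)-3-acetoxy-10-hydroxy-8-isopropyl-5-methylcyclotetradeca-1,5,7,11-tetraene-1,11-dicarboxylate (CNP0189703.2) | CC(=O)O[C@H]1/C=C(C(=O)OC)/CC/C=C(C(=O)OC)/[C@H](O)C/C(C(C)C)=C\C=C(C)\C1 | target

**Step count and risks**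
Total step count: 24. Longest linear sequence: 24 steps (1 → 35); compounds 6, 9 and 17 enter as purchased materials.

Steps most likely to fail:

1. Step 16 (key step). The chiral titanium Lewis acid may fail to activate the alkyl-substituted ynal enough for ring closure, so that oligomerisation wins. Hydrogen may also be taken from the C5 methyl group, or the facial selectivity at C3 may be poor. Fallback with known chemistry, from 23 back to 26: the C3–C4 bond is made intermolecularly and the ring is closed at C1≡C2 instead. C-Methylation of 23 (n-BuLi, MeI) gives the methyl-capped alkyne F1. A BINOL–titanium glyoxylate–ene reaction with ethyl glyoxylate ((R)-BINOL, TiCl2(OiPr)2, 4 Å molecular sieves, CH2Cl2, −30 °C) forms C3–C4 and C5=C6 and gives the (R)-hydroxy ester F2. Silylation (Et3SiOTf, 2,6-lutidine) gives the triethylsilyl ether F3, and iBu2AlH at −78 °C the aldehyde F4. Corey–Fuchs olefination (CBr4, PPh3, Zn) gives the dibromoalkene F5, and n-BuLi followed by MeI the diyne F6. Ring-closing alkyne metathesis with [Mo(≡CC6H4OMe-4)(OSiPh3)3] in toluene at high dilution gives the macrocyclic triethylsilyl ether F7, and PPTS in MeOH at 0 °C frees the C3 hydroxyl to give 26.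

2. Step 7. Tin hydride may add to the silyl-capped triple bond as well, or tin may be delivered to distal C12. Fallback, from 12 back to 14: an alkoxide-bound aluminium hydride can only reach the triple bond next to the alkoxide. Trans-hydroalumination of 12 with LiAlH4/AlCl3 (60:1) in THF, then I2 at −78 °C, should give the (Z)-2-iodo allylic alcohol F8. Methoxycarbonylation (Pd(PPh3)4, CO, MeOH, Et3N) then gives 14.

3. Step 3. The boron enolate may add with poor facial selectivity, which would lower the enantiomeric purity at C10 for the whole route. Fallback, from 5 back to 8: auxiliary control replaces reagent control. (R)-2-Hydroxy-1,2,2-triphenylethyl acetate is doubly deprotonated (LiN(iPr)2, THF), transmetalated with MgBr2 and added to 5 at −115 °C to give the hydroxy ester F9, which can be purified by crystallisation. Aminolysis with MeNH(OMe)·HCl and iPrMgCl gives the N-methoxy-N-methylamide F10, and addition of iPrMgCl gives 8.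

**Further compounds**
F1 | step 16 | (6E,8R,10E)-7-[(tert-butyldimethylsilyloxy)methyl]-10-isopropyl-13-methyl-8-(triisopropylsilyloxy)tetradeca-6,10,13-trien-2-yne | CC#CCC/C=C(CO[Si](C)(C)C(C)(C)C)/[C@H](O[Si](C(C)C)(C(C)C)C(C)C)C/C(C(C)C)=C\CC(C)=C
F2 | step 16 | ethyl (2R,4E,6E,9R,10E)-10-[(tert-butyldimethylsilyloxy)methyl]-2-hydroxy-7-isopropyl-4-methyl-9-(triisopropylsilyloxy)hexadeca-4,6,10-trien-14-ynoate | CCOC(=O)[C@H](O)C/C(C)=C/C=C(/C(C)C)C[C@@H](O[Si](C(C)C)(C(C)C)C(C)C)/C(CO[Si](C)(C)C(C)(C)C)=C/CCC#CC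
F3 | step 16 | 2-O-triethylsilyl ether of F2 | CCOC(=O)[C@H](O[Si](CC)(CC)CC)C/C(C)=C/C=C(/C(C)C)C[C@@H](O[Si](C(C)C)(C(C)C)C(C)C)/C(CO[Si](C)(C)C(C)(C)C)=C/CCC#CC
F4 | step 16 | (2R,4E,6E,9R,10E)-10-[(tert-butyldimethylsilyloxy)methyl]-7-isopropyl-4-methyl-2-(triethylsilyloxy)-9-(triisopropylsilyloxy)hexadeca-4,6,10-trien-14-ynal | O=C[C@H](O[Si](CC)(CC)CC)C/C(C)=C/C=C(/C(C)C)C[C@@H](O[Si](C(C)C)(C(C)C)C(C)C)/C(CO[Si](C)(C)C(C)(C)C)=C/CCC#CC
F5 | step 16 | (3R,5E,7E,10R,11E)-1,1-dibromo-11-[(tert-butyldimethylsilyloxy)methyl]-8-isopropyl-5-methyl-3-(triethylsilyloxy)-10-(triisopropylsilyloxy)heptadeca-1,5,7,11-tetraen-15-yne | BrC(Br)=C[C@H](O[Si](CC)(CC)CC)C/C(C)=C/C=C(/C(C)C)C[C@@H](O[Si](C(C)C)(C(C)C)C(C)C)/C(CO[Si](C)(C)C(C)(C)C)=C/CCC#CC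
F6 | step 16 | (4R,6E,8E,11R,12E)-12-[(tert-butyldimethylsilyloxy)methyl]-9-isopropyl-6-methyl-4-(triethylsilyloxy)-11-(triisopropylsilyloxy)octadeca-6,8,12-triene-2,16-diyne | CC#C[C@H](O[Si](CC)(CC)CC)C/C(C)=C/C=C(/C(C)C)C[C@@H](O[Si](C(C)C)(C(C)C)C(C)C)/C(CO[Si](C)(C)C(C)(C)C)=C/CCC#CC
F7 | step 16 | 3-O-triethylsilyl ether of 26 | CC[Si](CC)(CC)O[C@H]1C#CCC/C=C(CO[Si](C)(C)C(C)(C)C)/[C@H](O[Si](C(C)C)(C(C)C)C(C)C)C/C(C(C)C)=C\C=C(C)\C1
F8 | step 7 | (2E,5R,6Z)-6-iodo-3-isopropyl-11-(trimethylsilyl)undeca-2,6-dien-10-yne-1,5-diol | C[Si](C)(C)C#CCC/C=C(I)/[C@H](O)C/C(C(C)C)=C\CO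
F9 | step 3 | (1R)-2-hydroxy-1,2,2-triphenylethyl (3R)-3-hydroxy-9-(trimethylsilyl)nona-4,8-diynoate | O=C(C[C@@H](O)C#CCCC#C[Si](C)(C)C)O[C@H](c1ccccc1)C(O)(c1ccccc1)c1ccccc1
F10 | step 3 | (3R)-3-hydroxy-N-methoxy-N-methyl-9-(trimethylsilyl)nona-4,8-diynamide | CON(C)C(=O)C[C@@H](O)C#CCCC#C[Si](C)(C)C
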